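**Retrosynthetic overview** (cyclopenta[c]pyran numbering of the target, used for the open precursor 19 as well)

1. Target 22 ⇐ 21 by fluoride removal of a 2-(trimethylsilyl)ethyl group from the coumarin 4-oxygen. 21 ⇐ its open isomer 19 by a light-driven cycloisomerisation that forms C1–C7a and closes the dihydropyran, the last ring.
2. 19 ⇐ thioester 18 + isobutenylboronic acid (Liebeskind–Srogl). 18 ⇐ enol triflate 13 + cyclopentenylboronate 17 (Suzuki). 13 ⇐ coumarinylmethanol 6 + diazo thioester 10 (Rh-carbenoid O–H insertion, then O-triflation).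
3. Ring order: benzene ring bought; coumarin pyranone ring in step 1; cyclopentene bought as cyclopentenone, with its methyl stereocentre set by copper-catalysed asymmetric conjugate addition in step 9; dihydropyran last, in step 13.
4. Enabling feature: the exocyclic ketone on C3. In 19 its oxygen is 1,5 to the hydrogens on the OCH2 carbon that becomes C1 (through O2 and C3). The C3=C4 enol ether and the cyclopentene C4a=C7a double bond form a 2-alkoxy dienone ending at C7a. Hydrogen transfer therefore gives a C1 radical and spin density at C7a, six atoms apart.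

Key step: step 13

Remark: the Z geometry drawn for 13, 18 and 19 is the one expected from step 8; it is not critical, because the excited dienone in step 13 isomerises about this double bond.
Remark: in step 9 the (S,R,R) phosphoramidite is assumed to give the 3S enolate, as it does with six-membered enones; the antipodal ligand is used if a test run shows the opposite sense.

**Route**

Step 1
Reactants: 1 1-(2-hydroxy-6-methylphenyl)ethan-1-one
Product: 2 4-hydroxy-5-methyl-2H-chromen-2-one
Conditions: NaH, (EtO)2CO, toluene, 110 °C; then aq. HCl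
Reagents that add atoms: diethyl carbonate CCOC(=O)OCC
Why: Claisen-type C-acylation of the methyl ketone enolate by the carbonate and lactonisation onto the phenoxide is the standard 4-hydroxycoumarin synthesis; no stereocentre is formed.

Step 2
Reactants: 2 4-hydroxy-5-methyl-2H-chromen-2-one
Product: 4 4-chloro-5-methyl-2-oxo-2H-chromene-3-carbaldehyde, via iminium chloride 3 (not isolated)
Conditions: POCl3, DMF, 0 to 60 °C; then ice-water
Reagents that add atoms: N,N-dimethylformamide CN(C)C=O; phosphoryl chloride O=P(Cl)(Cl)Cl; water O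
Why: Vilsmeier–Haack reaction, which on 4-hydroxycoumarins formylates the nucleophilic C3 and replaces the vinylogous acid hydroxyl by chloride; water at work-up supplies the aldehyde oxygen.

Step 3
Reactants: 4 4-chloro-5-methyl-2-oxo-2H-chromene-3-carbaldehyde
Product: 5 5-methyl-2-oxo-4-[2-(trimethylsilyl)ethoxy]-2H-chromene-3-carbaldehyde
Conditions: Me3SiCH2CH2OH, Cs2CO3, MeCN, 0 °C to rt
Reagents that add atoms: 2-(trimethylsilyl)ethanol C[Si](C)(C)CCO
Why: Addition–elimination (vinylogous nucleophilic acyl substitution) at C4, which is activated by both the lactone carbonyl and the formyl group, as known for 4-chloro-3-formylcoumarins with alcohols.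

Step 4
Reactants: 5 5-methyl-2-oxo-4-[2-(trimethylsilyl)ethoxy]-2H-chromene-3-carbaldehyde
Product: 6 3-(hydroxymethyl)-5-methyl-4-[2-(trimethylsilyl)ethoxy]-2H-chromen-2-one
Conditions: NaBH4, CeCl3·7H2O, MeOH/THF, −20 °C
Reagents that add atoms: none
Why: Luche 1,2-reduction: the cerium-modified borohydride attacks the aldehyde and not C4 of the vinylogous ester or the lactone.

Step 5
Reactants: 7 2,2,6-trimethyl-4H-1,3-dioxin-4-one
Product: 9 S-ethyl 3-oxobutanethioate, via acetylketene 8 (not isolated)
Conditions: EtSH, toluene, 110 °C (sealed tube)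
Reagents that add atoms: ethanethiol CCS
Why: Thermal retro-[4+2] cleavage of the dioxinone releases acetylketene, which the thiol traps as the β-keto thioester (acetoacetylation).

Step 6
Reactants: 9 S-ethyl 3-oxobutanethioate
Product: 10 S-ethyl 2-diazo-3-oxobutanethioate
Conditions: 4-AcNHC6H4SO2N3, Et3N, MeCN, 0 °C to rt
Reagents that add atoms: 4-acetamidobenzenesulfonyl azide CC(=O)Nc1ccc(cc1)S(=O)(=O)N=[N+]=[N-]
Why: Regitz diazo transfer to the doubly activated methylene group.

Step 7
Reactants: 6 3-(hydroxymethyl)-5-methyl-4-[2-(trimethylsilyl)ethoxy]-2H-chromen-2-one; 10 S-ethyl 2-diazo-3-oxobutanethioate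
Product: 11 S-ethyl 2-({5-methyl-2-oxo-4-[2-(trimethylsilyl)ethoxy]-2H-chromen-3-yl}methoxy)-3-oxobutanethioate (racemic)
Conditions: Rh2(OAc)4 (1 mol %), CH2Cl2, 40 °C, slow addition of 10
Reagents that add atoms: none
Why: Rh-carbenoid O–H insertion of a 2-diazo-1,3-dicarbonyl compound into a primary alcohol; the new stereocentre is racemic and irrelevant because the carbon becomes sp2 in step 8.

Step 8
Reactants: 11 S-ethyl 2-({5-methyl-2-oxo-4-[2-(trimethylsilyl)ethoxy]-2H-chromen-3-yl}methoxy)-3-oxobutanethioate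
Product: 13 S-ethyl (2Z)-2-({5-methyl-2-oxo-4-[2-(trimethylsilyl)ethoxy]-2H-chromen-3-yl}methoxy)-3-[(trifluoromethanesulfonyl)oxy]but-2-enethioate, via potassium enolate 12 (not isolated)
Conditions: KN(SiMe3)2, 18-crown-6, THF, −78 °C; then Comins' reagent, −78 to 0 °C
Reagents that add atoms: N-(5-chloropyridin-2-yl)-1,1,1-trifluoro-N-[(trifluoromethyl)sulfonyl]methanesulfonamide FC(F)(F)S(=O)(=O)N(c1ccc(Cl)cn1)S(=O)(=O)C(F)(F)F
Why: O-sulfonylation of the ketone-derived enolate of a β-keto thioester (enol triflate formation); with potassium held by the crown ether the enolate is not chelated across the two carbonyl groups, so the triflate oxygen is expected anti to the thioester carbonyl, i.e. Z.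

Step 9
Reactants: 14 cyclopent-2-en-1-one
Product: 16 (3S)-3-methylcyclopent-1-en-1-yl trifluoromethanesulfonate, via zinc enolate 15 (not isolated)
Conditions: Me2Zn, Cu(OTf)2 (2 mol %), (S,R,R)-O,O'-(1,1'-binaphthyl-2,2'-diyl) N,N-bis(1-phenylethyl)phosphoramidite (4 mol %), toluene, −30 °C; then Tf2O, 0 °C
Reagents that add atoms: dimethylzinc C[Zn]C; trifluoromethanesulfonic anhydride FC(F)(F)S(=O)(=O)OS(=O)(=O)C(F)(F)F
Why: Copper-catalysed asymmetric conjugate addition of a methylzinc reagent, in which the chiral phosphoramidite–copper complex selects the enone face and so sets C3 as S, followed by O-triflation of the regiodefined zinc enolate, which fixes the double bond between C1 and C2.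

Step 10
Reactants: 16 (3S)-3-methylcyclopent-1-en-1-yl trifluoromethanesulfonate
Product: 17 4,4,5,5-tetramethyl-2-[(3S)-3-methylcyclopent-1-en-1-yl]-1,3,2-dioxaborolane
Conditions: B2pin2, PdCl2(PPh3)2 (3 mol %), PPh3, KOPh, toluene, 50 °C
Reagents that add atoms: bis(pinacolato)diboron CC1(C)OB(OC1(C)C)B1OC(C)(C)C(C)(C)O1
Why: Miyaura borylation of an alkenyl triflate; it occurs at C1 with no shift of the double bond and does not touch the C3 stereocentre.

Step 11
Reactants: 13 S-ethyl (2Z)-2-({5-methyl-2-oxo-4-[2-(trimethylsilyl)ethoxy]-2H-chromen-3-yl}methoxy)-3-[(trifluoromethanesulfonyl)oxy]but-2-enethioate; 17 4,4,5,5-tetramethyl-2-[(3S)-3-methylcyclopent-1-en-1-yl]-1,3,2-dioxaborolane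
Product: 18 S-ethyl (2Z)-2-({5-methyl-2-oxo-4-[2-(trimethylsilyl)ethoxy]-2H-chromen-3-yl}methoxy)-3-[(3S)-3-methylcyclopent-1-en-1-yl]but-2-enethioate
Conditions: Pd(dppf)Cl2 (5 mol %), K3PO4, THF/H2O (10:1), 50 °C
Reagents that add atoms: none
Why: Suzuki–Miyaura coupling of an electron-poor β-(triflyloxy)acrylate-type triflate proceeds with retention of double-bond geometry, and a thioester is not attacked by zerovalent palladium unless a copper carboxylate is present; the stereocentre of 17 is remote from the reacting carbon.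

Step 12
Reactants: 18 S-ethyl (2Z)-2-({5-methyl-2-oxo-4-[2-(trimethylsilyl)ethoxy]-2H-chromen-3-yl}methoxy)-3-[(3S)-3-methylcyclopent-1-en-1-yl]but-2-enethioate
Product: 19 (2Z)-6-methyl-2-[(3S)-3-methylcyclopent-1-en-1-yl]-3-({5-methyl-2-oxo-4-[2-(trimethylsilyl)ethoxy]-2H-chromen-3-yl}methoxy)hepta-2,5-dien-4-one
Conditions: Me2C=CHB(OH)2, Pd2(dba)3 (2.5 mol %), tri(2-furyl)phosphine, CuO2CC4H3S (copper thiophene-2-carboxylate, 1.5 equiv), THF, 50 °C
Reagents that add atoms: (2-methylprop-1-en-1-yl)boronic acid CC(C)=CB(O)O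
Why: Liebeskind–Srogl ketone synthesis: under base-free conditions the copper carboxylate activates only the C(O)–S bond toward palladium and transfers the alkenyl group from boron, so the lactone, enol ether and silyl group are untouched.

Step 13
Reactants: 19 (2Z)-6-methyl-2-[(3S)-3-methylcyclopent-1-en-1-yl]-3-({5-methyl-2-oxo-4-[2-(trimethylsilyl)ethoxy]-2H-chromen-3-yl}methoxy)hepta-2,5-dien-4-one
Product: 21 3-[(1R,4aS,7S,7aR)-4,7-dimethyl-3-(3-methylbut-2-enoyl)-1,4a,5,6,7,7a-hexahydrocyclopenta[c]pyran-1-yl]-5-methyl-4-[2-(trimethylsilyl)ethoxy]-2H-chromen-2-one, via dienol 20 (not isolated)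
Conditions: hν (385 nm LEDs), degassed MeCN (0.005 M), 20 °C; then DBU (0.2 equiv), rt to 50 °C
Reagents that add atoms: none
Why: Proposed new method: n→π* excitation of the 2-alkoxy dienone lets the carbonyl oxygen take a hydrogen from the OCH2 group through a six-membered transition state (type-two Norrish 1,5-hydrogen transfer); the α-oxy coumarinylmethyl radical then combines with the hydroxypentadienyl radical at its terminus C7a, which closes the dihydropyran by radical recombination, formally 6-endo on the cyclopentene double bond, to give dienol 20, and DBU moves it to the conjugated ketone. The closest known reactions are the photocyclisation of 3-alkoxy-2-arylchromones (2-alkoxy enones with an unsaturated β-substituent) to pyrano-fused products by the same hydrogen transfer and vinylogous ring closure, and the Norrish–Yang cyclisation of α-alkoxy ketones. C7a is set by approach of the C1 radical anti to the adjacent C7 methyl group, C1 by the aryl group taking the outside (pseudo-equatorial) position in the closing ring, and C4a by base equilibration through the dienolate to the cis-fused isomer, since trans fusion would strain the half-chair/cyclopentane pair and put C5 in the plane of the C4 methyl. The step needs site selectivity in hydrogen transfer and ring-size selectivity: only the OCH2 hydrogens are both doubly activated (α-oxygen, allylic to coumarin C3=C4) and within six-membered reach, four-membered closure at the carbonyl carbon or C4 would give strained alkylidene oxetanes, and C–O β-cleavage is disfavoured because that bond lies in the nodal plane of the radical π system. E/Z isomerisation of the excited dienone only feeds the reactive Z isomer, and 385 nm light is not absorbed by the coumarin and only weakly by 21. The step is an isomerisation and forms no co-product.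

Step 14
Reactants: 21 3-[(1R,4aS,7S,7aR)-4,7-dimethyl-3-(3-methylbut-2-enoyl)-1,4a,5,6,7,7a-hexahydrocyclopenta[c]pyran-1-yl]-5-methyl-4-[2-(trimethylsilyl)ethoxy]-2H-chromen-2-one
Product: 22 4-hydroxy-3-[(1R,4aS,7S,7aR)-4,7-dimethyl-3-(3-methylbut-2-enoyl)-1,4a,5,6,7,7a-hexahydrocyclopenta[c]pyran-1-yl]-5-methyl-2H-chromen-2-one (CNP0297827.1)
Conditions: Bu4NF, AcOH (1:1), THF, 0 °C to rt
Reagents that add atoms: none
Why: Fluoride attacks silicon and the coumarin-4-olate, a carboxylate-like leaving group, departs with loss of ethene (β-silyl fragmentation, as in cleavage of 2-(trimethylsilyl)ethyl esters), while acetic acid buffering keeps base away from the enone and the C1 ether; no stereocentre is touched.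

**Compound list**

1 | 1-(2-hydroxy-6-methylphenyl)ethan-1-one | CC(=O)c1c(C)cccc1O | starting material
2 | 4-hydroxy-5-methyl-2H-chromen-2-one | Cc1cccc2oc(=O)cc(O)c12 | intermediate
3 | [(4-chloro-5-methyl-2-oxo-2H-chromen-3-yl)methylidene]dimethylammonium chloride | C[N+](C)=Cc1c(Cl)c2c(C)cccc2oc1=O.[Cl-] | intermediate
4 | 4-chloro-5-methyl-2-oxo-2H-chromene-3-carbaldehyde | O=Cc1c(Cl)c2c(C)cccc2oc1=O | intermediate
5 | 5-methyl-2-oxo-4-[2-(trimethylsilyl)ethoxy]-2H-chromene-3-carbaldehyde | O=Cc1c(OCC[Si](C)(C)C)c2c(C)cccc2oc1=O | intermediate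
6 | 3-(hydroxymethyl)-5-methyl-4-[2-(trimethylsilyl)ethoxy]-2H-chromen-2-one | OCc1c(OCC[Si](C)(C)C)c2c(C)cccc2oc1=O | intermediate
7 | 2,2,6-trimethyl-4H-1,3-dioxin-4-one | CC1=CC(=O)OC(C)(C)O1 | starting material
8 | acetylketene (but-1-ene-1,3-dione) | CC(=O)C=C=O | intermediate
9 | S-ethyl 3-oxobutanethioate | CCSC(=O)CC(C)=O | intermediate
10 | S-ethyl 2-diazo-3-oxobutanethioate | CCSC(=O)C(=[N+]=[N-])C(C)=O | intermediate
11 | S-ethyl 2-({5-methyl-2-oxo-4-[2-(trimethylsilyl)ethoxy]-2H-chromen-3-yl}methoxy)-3-oxobutanethioate, racemic | CCSC(=O)C(OCc1c(OCC[Si](C)(C)C)c2c(C)cccc2oc1=O)C(C)=O | intermediate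
12 | potassium (Z)-enolate of 11 (enolate oxygen on the former acetyl carbon, syn to the ether oxygen) | CCSC(=O)/C(OCc1c(OCC[Si](C)(C)C)c2c(C)cccc2oc1=O)=C(\C)[O-].[K+] | intermediate
13 | S-ethyl (2Z)-2-({5-methyl-2-oxo-4-[2-(trimethylsilyl)ethoxy]-2H-chromen-3-yl}methoxy)-3-[(trifluoromethanesulfonyl)oxy]but-2-enethioate | CCSC(=O)/C(OCc1c(OCC[Si](C)(C)C)c2c(C)cccc2oc1=O)=C(\C)OS(=O)(=O)C(F)(F)F | intermediate
14 | cyclopent-2-en-1-one | O=C1CCC=C1 | starting material
15 | methylzinc (3S)-3-methylcyclopent-1-en-1-olate | C[C@H]1CCC(O[Zn]C)=C1 | intermediate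
16 | (3S)-3-methylcyclopent-1-en-1-yl trifluoromethanesulfonate | C[C@H]1CCC(OS(=O)(=O)C(F)(F)F)=C1 | intermediate
17 | 4,4,5,5-tetramethyl-2-[(3S)-3-methylcyclopent-1-en-1-yl]-1,3,2-dioxaborolane | C[C@H]1CCC(B2OC(C)(C)C(C)(C)O2)=C1 | intermediate
18 | S-ethyl (2Z)-2-({5-methyl-2-oxo-4-[2-(trimethylsilyl)ethoxy]-2H-chromen-3-yl}methoxy)-3-[(3S)-3-methylcyclopent-1-en-1-yl]but-2-enethioate | CCSC(=O)/C(OCc1c(OCC[Si](C)(C)C)c2c(C)cccc2oc1=O)=C(\C)C1=C[C@@H](C)CC1 | intermediate
19 | (2Z)-6-methyl-2-[(3S)-3-methylcyclopent-1-en-1-yl]-3-({5-methyl-2-oxo-4-[2-(trimethylsilyl)ethoxy]-2H-chromen-3-yl}methoxy)hepta-2,5-dien-4-one | CC(C)=CC(=O)/C(OCc1c(OCC[Si](C)(C)C)c2c(C)cccc2oc1=O)=C(\C)C1=C[C@@H](C)CC1 | intermediate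
20 | dienol tautomer of 21: (1R,7S,7aR)-configured 5,6,7,7a-tetrahydro-1H-cyclopenta[c]pyran with endocyclic C4=C4a, exocyclic C3=C(OH)–CH=CMe2 (hydroxyl syn to O2), and the protected coumarin at C1 | O/C(C=C(C)C)=C1/C(C)=C2CC[C@H](C)[C@H]2[C@H](c2c(OCC[Si](C)(C)C)c3c(C)cccc3oc2=O)O1 | intermediate
21 | 3-[(1R,4aS,7S,7aR)-4,7-dimethyl-3-(3-methylbut-2-enoyl)-1,4a,5,6,7,7a-hexahydrocyclopenta[c]pyran-1-yl]-5-methyl-4-[2-(trimethylsilyl)ethoxy]-2H-chromen-2-one | CC(C)=CC(=O)C1=C(C)[C@H]2CC[C@H](C)[C@H]2[C@H](c2c(OCC[Si](C)(C)C)c3c(C)cccc3oc2=O)O1 | intermediate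
22 | 4-hydroxy-3-[(1R,4aS,7S,7aR)-4,7-dimethyl-3-(3-methylbut-2-enoyl)-1,4a,5,6,7,7a-hexahydrocyclopenta[c]pyran-1-yl]-5-methyl-2H-chromen-2-one (CNP0297827.1) | CC(C)=CC(=O)C1=C(C)[C@H]2CC[C@H](C)[C@H]2[C@H](c2c(O)c3c(C)cccc3oc2=O)O1 | target

**Summary**

Total step count: 14. Longest linear sequence: 10 steps (1, 2, 3, 4, 7, 8, 11, 12, 13, 14).

Steps most likely to fail:

1. Step 13 (key step). The excited dienone may lose its energy by E/Z isomerisation or by photoenolisation through the C4 methyl group faster than it abstracts the OCH2 hydrogen. The enone may also add across the coumarin C3=C4 bond, or ring closure may be poorly selective at C1. Fallback with known chemistry, forming the same bond: from 19, a ground-state radical chain under polarity-reversal catalysis, with tri-tert-butoxysilanethiol (10 mol %) and di-tert-butyl hyponitrite in benzene at 60 °C. The thiyl radical removes the hydridic OCH2 hydrogen, the α-oxy radical adds to the dienone terminus C7a, and the resulting electrophilic radical takes hydrogen back from the thiol at oxygen (giving dienol 20) or at C4a. DBU then converges the material on 21, where the route is rejoined. This is the thiol-catalysed radical-chain hydroalkylation known for ethers and acetals with electron-poor alkenes; it makes no compound outside the list (F0).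

2. Step 12. Acyl transfer may be slow at the hindered, tetrasubstituted α-alkoxyacryloyl thioester, so that protodeboronation of the alkenylboronic acid or decarbonylation takes over. Fallback: from 18, Fukuyama reduction (Et3SiH, Pd/C, acetone, rt) should give the aldehyde (2Z)-2-({5-methyl-2-oxo-4-[2-(trimethylsilyl)ethoxy]-2H-chromen-3-yl}methoxy)-3-[(3S)-3-methylcyclopent-1-en-1-yl]but-2-enal F1. Addition of Me2C=CHMgBr in THF at −78 °C, where the aldehyde reacts well before the lactone, should give the bis-allylic alcohol (2Z)-6-methyl-2-[(3S)-3-methylcyclopent-1-en-1-yl]-3-({5-methyl-2-oxo-4-[2-(trimethylsilyl)ethoxy]-2H-chromen-3-yl}methoxy)hepta-2,5-dien-4-ol F2 as both carbinol epimers. Oxidation with MnO2 in CH2Cl2 returns to 19.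

3. Step 9. Methyl transfer to the five-membered enone may be poorly enantioselective, and the zinc enolate may condense with unreacted enone before it is trapped. Fallback: from 14, MeLi (Et2O, −78 °C) gives 1-methylcyclopent-2-en-1-ol F3. Pyridinium chlorochromate (C5H5NH[CrO3Cl], CH2Cl2) effects oxidative 1,3-transposition to 3-methylcyclopent-2-en-1-one F4. Copper-hydride asymmetric conjugate reduction (CuCl, NaOt-Bu, the p-Tol-BINAP enantiomer that gives 3S, Ph2SiH2, toluene) gives the regiodefined silyl enol ether [(3S)-3-methylcyclopent-1-en-1-yl]oxy(diphenyl)silane F5. MeLi in THF releases lithium (3S)-3-methylcyclopent-1-en-1-olate F6, which Comins' reagent converts into 16.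

**Further compounds**

F0 | step 13 | none | none
F1 | step 12 | (2Z)-2-({5-methyl-2-oxo-4-[2-(trimethylsilyl)ethoxy]-2H-chromen-3-yl}methoxy)-3-[(3S)-3-methylcyclopent-1-en-1-yl]but-2-enal | O=C/C(OCc1c(OCC[Si](C)(C)C)c2c(C)cccc2oc1=O)=C(\C)C1=C[C@@H](C)CC1
F2 | step 12 | (2Z)-6-methyl-2-[(3S)-3-methylcyclopent-1-en-1-yl]-3-({5-methyl-2-oxo-4-[2-(trimethylsilyl)ethoxy]-2H-chromen-3-yl}methoxy)hepta-2,5-dien-4-ol, both C4 epimers | CC(C)=CC(O)/C(OCc1c(OCC[Si](C)(C)C)c2c(C)cccc2oc1=O)=C(\C)C1=C[C@@H](C)CC1
F3 | step 9 | 1-methylcyclopent-2-en-1-ol, racemic | CC1(O)CCC=C1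
F4 | step 9 | 3-methylcyclopent-2-en-1-one | CC1=CC(=O)CC1
F5 | step 9 | [(3S)-3-methylcyclopent-1-en-1-yl]oxy(diphenyl)silane | C[C@H]1CCC(O[SiH](c2ccccc2)c2ccccc2)=C1
F6 | step 9 | lithium (3S)-3-methylcyclopent-1-en-1-olate | C[C@H]1CCC([O-])=C1.[Li+]
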